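**Retrosynthetic overview**
1. 18 ⇐ 2,3-dialdehyde 17 (enol-acetal closure and acetylation form the dihydropyran last) ⇐ ozonolysis of cyclopentene 16.
2. 16 ⇐ spiro-formal 15 of triol 14: oxonium–ene closure of the oxepane (C15–C4 bond; alkene moves from C3=C4 to C2=C3).
3. 14 ⇐ vinyl sulfide 9 + ethyl diazoacetate 10 (cyclopropane), then CH2O, LiAlH4 and desulfurisation.
4. 9 ⇐ cycloheptenone 7 ⇐ cyclobutanone 6: three-carbon radical ring expansion (key step), then MeMgBr.
5. 6 ⇐ 1 + 4. Ring order: cyclopentene (in 1) → cycloheptenone → cyclopropane → oxepane → dihydropyran.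

Assumption and notation: 1 (single (1S,5R) enantiomer) and 4 are taken as purchasable; the comments use the aromadendrane locants of the target (C1/C5 ring fusion, C2 acetal, C3=C4 enol ether, C6/C7/C11 cyclopropane, C10 carbinol, C12 endo CH2O, C13 exo CH2OAc, C15 the CH2 on C4).

**Step 1**
Reactants: 1 (1S,5R)-bicyclo[3.2.0]hept-2-en-6-one
Product: 3 7-(phenylsulfanyl)-6-(trimethylsilyloxy)bicyclo[3.2.0]hepta-2,6-diene, via sulfenylated ketone 2 (not isolated)
Conditions: LiN(iPr)2, THF, −78 °C; PhSSO2Ph; then LiN(iPr)2, Me3SiCl, −78 → 0 °C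
Reagents that add atoms: S-phenyl benzenethiosulfonate O=S(=O)(Sc1ccccc1)c1ccccc1; chlorotrimethylsilane C[Si](C)(C)Cl
Why: The cyclobutanone can only enolise toward C6 (a bridgehead enolate is too strained), so sulfenylation and then O-silylation of the more acidic α-thio ketone are regioselective in one flask (enolate sulfenylation, silyl enol ether formation); no stereocentre is created.

**Step 2**
Reactants: 3 7-(phenylsulfanyl)-6-(trimethylsilyloxy)bicyclo[3.2.0]hepta-2,6-diene; 4 1-bromo-3-(methylsulfanyl)propane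
Product: 6 7-[3-bromo-1-(methylsulfanyl)propyl]-7-(phenylsulfanyl)bicyclo[3.2.0]hept-2-en-6-one, via chloro sulfide 5 (not isolated)
Conditions: 4, N-chlorosuccinimide, CCl4, 0 → 25 °C, filter; then 3, ZnBr2 (5 mol %), CH2Cl2, −40 → 0 °C
Reagents that add atoms: none
Why: N-Chlorosuccinimide chlorinates the sulfide at its internal α-carbon and ZnBr2 ionises the chloro sulfide to a thionium ion that alkylates the thio-substituted enol silane at C6 on the convex face (Paterson–Fleming α-thioalkylation of a silyl enol ether); the two new centres (C6, C7) become trigonal in step 3.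

**Step 3**
Reactants: 6 7-[3-bromo-1-(methylsulfanyl)propyl]-7-(phenylsulfanyl)bicyclo[3.2.0]hept-2-en-6-one
Product: 7 cis-8-(phenylsulfanyl)-3,3a,5,6-tetrahydroazulen-4(8aH)-one
Conditions: Bu3SnH (1.2 equiv, syringe pump), AIBN, benzene (0.01 M), 80 °C
Reagents that add atoms: none
Why: Key ring expansion: the primary C9 radical adds to the strained C10 carbonyl, the alkoxy radical cleaves the C6–C10 bond to the sulfur-stabilised radical, and loss of MeS• from C7 fixes the C6=C7 bond as a vinyl sulfide (Dowd–Beckwith three-carbon ring expansion ended by β-scission of a thiyl radical); bromine abstraction should outrun attack of tin on either sulfide, and the cis ring fusion of 1 is untouched.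

**Step 4**
Reactants: 7 cis-8-(phenylsulfanyl)-3,3a,5,6-tetrahydroazulen-4(8aH)-one
Product: 9 4-methyl-8-(phenylsulfanyl)-4-(trimethylsilyloxy)-3,3a,4,5,6,8a-hexahydroazulene, via tertiary alcohol 8 (not isolated)
Conditions: MeMgBr, CeCl3, THF, −78 °C; then Me3SiOTf, 2,6-lutidine, −78 → 0 °C
Reagents that add atoms: methylmagnesium bromide C[Mg]Br; trimethylsilyl trifluoromethanesulfonate C[Si](C)(C)OS(=O)(=O)C(F)(F)F
Why: The organocerium reagent adds to the C10 ketone from the convex face, anti to the cis-fused cyclopentene, which sets C10 with CH3 cis to H-1 and oxygen on the concave face (Grignard 1,2-addition), and in situ silylation keeps the hydroxyl from intercepting the carbenoid of step 5.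

**Step 5**
Reactants: 9 4-methyl-8-(phenylsulfanyl)-4-(trimethylsilyloxy)-3,3a,4,5,6,8a-hexahydroazulene; 10 ethyl diazoacetate
Product: 11 ethyl 4-methyl-7b-(phenylsulfanyl)-4-(trimethylsilyloxy)-1a,2,3,4,4a,5,7a,7b-octahydro-1H-cyclopropa[e]azulene-1-carboxylate
Conditions: 10 (1.5 equiv, syringe pump), Rh2(OAc)4 (1 mol %), CH2Cl2, 25 °C
Reagents that add atoms: none
Why: The electrophilic rhodium carbenoid is taken up by the electron-rich vinyl sulfide (through its sulfur ylide) much faster than by the isolated cyclopentene and closes the cyclopropane on the face anti to the cyclopentene ring, cis to H-5, which sets C6 and C7 (metal-carbenoid cyclopropanation of a vinyl sulfide); the ester epimers at C11 converge in step 6.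

**Step 6**
Reactants: 11 ethyl 4-methyl-7b-(phenylsulfanyl)-4-(trimethylsilyloxy)-1a,2,3,4,4a,5,7a,7b-octahydro-1H-cyclopropa[e]azulene-1-carboxylate
Product: 13 1,1-bis(hydroxymethyl)-4-methyl-7b-(phenylsulfanyl)-1a,2,3,4,4a,5,7a,7b-octahydro-1H-cyclopropa[e]azulen-4-ol, via hydroxymethyl ester 12 (not isolated)
Conditions: LiN(iPr)2, THF, −78 °C; CH2O (gas); then LiAlH4, 0 → 25 °C; aqueous NaOH work-up; K2CO3, MeOH, 25 °C
Reagents that add atoms: formaldehyde C=O
Why: The cyclopropyl ester enolate is hydroxymethylated and the ester reduced in the same flask, so C11 carries two CH2OH groups and is no longer a stereocentre (ester enolate aldol with formaldehyde, LiAlH4 reduction), and basic methanolysis frees the tertiary alcohol without exposing the thio-substituted cyclopropane to acid.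

**Step 7**
Reactants: 13 1,1-bis(hydroxymethyl)-4-methyl-7b-(phenylsulfanyl)-1a,2,3,4,4a,5,7a,7b-octahydro-1H-cyclopropa[e]azulen-4-ol
Product: 14 1,1-bis(hydroxymethyl)-4-methyl-1a,2,3,4,4a,5,7a,7b-octahydro-1H-cyclopropa[e]azulen-4-ol
Conditions: lithium 4,4′-di-tert-butylbiphenylide (6 equiv), THF, −78 °C; then MeOH
Reagents that add atoms: none
Why: Reductive lithiation cleaves the cyclopropyl C6–SPh bond and the cyclopropyllithium is protonated in the only low-strain, cis-fused bicyclo[5.1.0] arrangement (Cohen reductive lithiation of a cyclopropyl phenyl sulfide); the isolated alkene and the alkoxides are inert to the arene radical anion at −78 °C.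

**Step 8**
Reactants: 14 1,1-bis(hydroxymethyl)-4-methyl-1a,2,3,4,4a,5,7a,7b-octahydro-1H-cyclopropa[e]azulen-4-ol
Product: 15 4′-methyl-1a′,2′,3′,4′,4a′,5′,7a′,7b′-octahydrospiro[1,3-dioxane-5,1′-cyclopropa[e]azulen]-4′-ol
Conditions: CH2(OMe)2 (1.1 equiv), camphorsulfonic acid (cat.), 4 Å molecular sieves, CH2Cl2, 25 °C
Reagents that add atoms: dimethoxymethane COCOC
Why: Acid-catalysed acetal exchange closes the six-membered formal on the 1,3-diol much faster than the hindered tertiary alcohol reacts (transacetalisation), and it brings in C15 while masking both primary alcohols as one symmetric unit.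

**Step 9**
Reactants: 15 4′-methyl-1a′,2′,3′,4′,4a′,5′,7a′,7b′-octahydrospiro[1,3-dioxane-5,1′-cyclopropa[e]azulen]-4′-ol
Product: 16 12,15-epoxyaromadendr-2-ene-10,13-diol
Conditions: In(OTf)3 (10 mol %), 4 Å molecular sieves, CH2Cl2, −20 → 0 °C
Reagents that add atoms: none
Why: Proposed new method: the Lewis acid opens the symmetric spiro-formal reversibly to either ROCH2+ oxocarbenium ion, only the endo (C12–O) ion can reach the cyclopentene, and it adds to C4 with suprafacial transfer of H-2 to oxygen through a six-membered transition state (oxonium–ene), so one isomerisation forms the C15–C4 bond and the oxepane, moves the alkene to C2=C3 and releases the exo C13–OH, the closest known chemistry being intramolecular oxonium–ene (Prins) cyclisations of acetals and Lewis-acid opening of 1,3-dioxane acetals; C4 becomes a stereocentre (C15 cis to C6) that turns trigonal in step 10.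

**Step 10**
Reactants: 16 12,15-epoxyaromadendr-2-ene-10,13-diol
Product: 18 CNP0250836.3, via dialdehyde 17 (not isolated)
Conditions: O3, CH2Cl2, −78 °C; Me2S, −78 → 25 °C; then Ac2O, pyridine, 0 → 25 °C
Reagents that add atoms: ozone [O-][O+]=O; acetic anhydride CC(=O)OC(C)=O
Why: Ozone cleaves the only alkene to the 2,3-dialdehyde, the C3 enol adds to C2=O to give the cyclic enol hemiacetal, and acetic anhydride acetylates the lactol and the primary C13–OH but not the tertiary C10–OH (ozonolysis, lactol formation, acetylation); the C2 acetate is expected in the anomerically favoured axial position trans to the C1–C10 bond, as in iridoid aglycone acetates, which sets C2.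

**Compound list**
1 | (1S,5R)-bicyclo[3.2.0]hept-2-en-6-one | O=C1C[C@H]2C=CC[C@@H]12 | starting material
2 | 7-(phenylsulfanyl)bicyclo[3.2.0]hept-2-en-6-one (bridgeheads as in 1; C7 epimers) | O=C1C(Sc2ccccc2)[C@H]3C=CC[C@@H]13 | intermediate
3 | 7-(phenylsulfanyl)-6-(trimethylsilyloxy)bicyclo[3.2.0]hepta-2,6-diene (bridgeheads as in 1) | C[Si](C)(C)OC1=C(Sc2ccccc2)[C@H]3C=CC[C@@H]13 | intermediate
4 | 1-bromo-3-(methylsulfanyl)propane | CSCCCBr | starting material
5 | 3-bromo-1-chloro-1-(methylsulfanyl)propane (racemic) | CSC(Cl)CCBr | intermediate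
6 | 7-[3-bromo-1-(methylsulfanyl)propyl]-7-(phenylsulfanyl)bicyclo[3.2.0]hept-2-en-6-one (chain exo; both epimers at the chain CH–S) | O=C1[C@](Sc2ccccc2)(C(SC)CCBr)[C@H]3C=CC[C@@H]13 | intermediate
7 | cis-8-(phenylsulfanyl)-3,3a,5,6-tetrahydroazulen-4(8aH)-one | O=C1CCC=C(Sc2ccccc2)[C@H]3C=CC[C@@H]13 | intermediate
8 | cis-fused 4-methyl-8-(phenylsulfanyl)-3,3a,4,5,6,8a-hexahydroazulen-4-ol (OH trans to H-3a) | C[C@]1(O)CCC=C(Sc2ccccc2)[C@H]3C=CC[C@@H]13 | intermediate
9 | 4-methyl-8-(phenylsulfanyl)-4-(trimethylsilyloxy)-3,3a,4,5,6,8a-hexahydroazulene (silyl ether of 8) | C[C@]1(O[Si](C)(C)C)CCC=C(Sc2ccccc2)[C@H]3C=CC[C@@H]13 | intermediate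
10 | ethyl diazoacetate | CCOC(=O)C=[N+]=[N-] | starting material
11 | ethyl 4-methyl-7b-(phenylsulfanyl)-4-(trimethylsilyloxy)-1a,2,3,4,4a,5,7a,7b-octahydro-1H-cyclopropa[e]azulene-1-carboxylate (cyclopropane cis to H-7a and to the 4-methyl; ester exo) | C[C@]1(O[Si](C)(C)C)CC[C@@H]4[C@@H](C(=O)OCC)[C@]4(Sc2ccccc2)[C@H]3C=CC[C@@H]13 | intermediate
12 | ethyl 1-(hydroxymethyl)-4-methyl-7b-(phenylsulfanyl)-4-(trimethylsilyloxy)-1a,2,3,4,4a,5,7a,7b-octahydro-1H-cyclopropa[e]azulene-1-carboxylate (CH2OH exo) | C[C@]1(O[Si](C)(C)C)CC[C@@H]4[C@](CO)(C(=O)OCC)[C@]4(Sc2ccccc2)[C@H]3C=CC[C@@H]13 | intermediate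
13 | 1,1-bis(hydroxymethyl)-4-methyl-7b-(phenylsulfanyl)-1a,2,3,4,4a,5,7a,7b-octahydro-1H-cyclopropa[e]azulen-4-ol | C[C@]1(O)CC[C@@H]4C(CO)(CO)[C@]4(Sc2ccccc2)[C@H]3C=CC[C@@H]13 | intermediate
14 | 1,1-bis(hydroxymethyl)-4-methyl-1a,2,3,4,4a,5,7a,7b-octahydro-1H-cyclopropa[e]azulen-4-ol | C[C@]1(O)CC[C@@H]3C(CO)(CO)[C@@H]3[C@H]2C=CC[C@@H]12 | intermediate
15 | 4′-methyl-1a′,2′,3′,4′,4a′,5′,7a′,7b′-octahydrospiro[1,3-dioxane-5,1′-cyclopropa[e]azulen]-4′-ol | C[C@]1(O)CC[C@@H]3C4(COCOC4)[C@@H]3[C@H]2C=CC[C@@H]12 | intermediate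
16 | 12,15-epoxyaromadendr-2-ene-10,13-diol (oxepane C12–O–C15; C15 on C4 cis to C6) | C[C@]1(O)CC[C@@H]2[C@]3(CO)COC[C@H]4C=C[C@@H]1[C@H]4[C@H]23 | intermediate
17 | 12,15-epoxy-10,13-dihydroxy-2,3-secoaromadendrane-2,3-dial | C[C@]1(O)CC[C@@H]2[C@]3(CO)COC[C@@H](C=O)[C@@H]([C@H]1C=O)[C@H]23 | intermediate
18 | CNP0250836.3 (2,13-di-O-acetyl 2,3-secoaromadendrane enol acetal) | CC(=O)OC[C@@]12COCC3=CO[C@H](OC(C)=O)[C@@H]4[C@H]3[C@@H]1[C@@H]2CC[C@]4(C)O | target

**Step count and risks**
Total steps: 10. Longest linear sequence: 10 steps (1 → 18); 4 and 10 are used as bought.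

Step 3 (ring expansion; risks are premature reduction of the radical and the wrong β-scission). The fallback sets out from 3 and comes back at 7. Mukaiyama aldol of 3 with 3-iodopropanal (TiCl4, CH2Cl2, −78 °C) gives the iodo aldol F1. MsCl and Et3N give the mesylate F2, which cannot eliminate because C6 carries no hydrogen. t-BuLi (2 equiv, Et2O–pentane, −100 °C) effects iodine–lithium exchange and closure onto the ketone to the cyclobutanol mesylate F3. Its alkoxide undergoes Grob fragmentation on warming to give 7; only the C7 epimer with the mesylate antiperiplanar to the C6–C10 bond can fragment.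

Step 9 (the new oxonium–ene closure). The fallback uses known reactions, sets out from 15 and comes back at 18. SeO2/t-BuOOH allylic hydroxylation gives the C2 alcohol F4. KH and Bu3SnCH2I give the stannylmethyl ether F5. n-BuLi triggers tin–lithium exchange and [2,3]-Wittig–Still rearrangement to the C4-hydroxymethyl alkene F6. MsCl/Et3N gives the primary mesylate F7. Me2BBr, then aqueous NaHCO3, cleaves the formal to the diol mesylate F8. K2CO3 in MeOH closes the oxepane by Williamson etherification (only the endo alkoxide reaches C15) to the C4-epimeric oxepane F9. The conditions of step 10 applied to F9 give 18, because C4 becomes trigonal.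

Step 10 (one-flask ozonolysis and acetalisation; risks are an anomer mixture, elimination of the β-alkoxy aldehyde and a competing lactol with the C10–OH). The fallback sets out from 16 and comes back at 18. Ozonolysis in CH2Cl2–MeOH, Me2S, then pyridinium p-toluenesulfonate in MeOH with removal of methanol gives the isolable, equilibrated methyl acetal F10. Ac2O/pyridine gives the C13 acetate F11. Acetolysis (AcOH, catalytic camphorsulfonic acid, 0 °C) exchanges OMe for OAc under anomeric control to give 18.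

**Further compounds**
F1 | step 3 | 7-(1-hydroxy-3-iodopropyl)-7-(phenylsulfanyl)bicyclo[3.2.0]hept-2-en-6-one | O=C1[C@](Sc2ccccc2)(C(O)CCI)[C@H]3C=CC[C@@H]13
F2 | step 3 | methanesulfonate of F1 | O=C1[C@](Sc2ccccc2)(C(OS(C)(=O)=O)CCI)[C@H]3C=CC[C@@H]13
F3 | step 3 | tricyclic cyclobutanol mesylate (C9–C10 bond closed) | OC12CCC(OS(C)(=O)=O)C1(Sc3ccccc3)[C@H]4C=CC[C@@H]24
F4 | step 9 | C2 allylic alcohol of 15 (OH cis to H-1) | C[C@]1(O)CC[C@@H]3C4(COCOC4)[C@@H]3[C@H]2C=C[C@H](O)[C@@H]12
F5 | step 9 | (tributylstannyl)methyl ether of F4 | C[C@]1(O)CC[C@@H]3C4(COCOC4)[C@@H]3[C@H]2C=C[C@H](OC[Sn](CCCC)(CCCC)CCCC)[C@@H]12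
F6 | step 9 | C4-hydroxymethyl C2=C3 alkene formal | C[C@]1(O)CC[C@@H]3C4(COCOC4)[C@@H]3[C@H]2[C@H](CO)C=C[C@@H]12
F7 | step 9 | methanesulfonate of F6 | C[C@]1(O)CC[C@@H]3C4(COCOC4)[C@@H]3[C@H]2[C@H](COS(C)(=O)=O)C=C[C@@H]12
F8 | step 9 | diol mesylate (formal removed) | C[C@]1(O)CC[C@@H]3C(CO)(CO)[C@@H]3[C@H]2[C@H](COS(C)(=O)=O)C=C[C@@H]12
F9 | step 9 | C4 epimer of 16 | C[C@]1(O)CC[C@@H]2[C@]3(CO)COC[C@@H]4C=C[C@@H]1[C@H]4[C@H]23
F10 | step 10 | C2 methyl acetal with free C13–OH | OC[C@@]12COCC3=CO[C@H](OC)[C@@H]4[C@H]3[C@@H]1[C@@H]2CC[C@]4(C)O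
F11 | step 10 | C13 acetate of F10 | CC(=O)OC[C@@]12COCC3=CO[C@H](OC)[C@@H]4[C@H]3[C@@H]1[C@@H]2CC[C@]4(C)O
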